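## Retrosynthetic overview

- Numbering follows the open C20 chain. C1=C2 is the vinyl group; the oxane ring is O, C3, C4, C5, C6(Br), C7; C8 and C9 are the linker; the carbocycle is C10, C11(OH), C12, C13, C14(Br), C15(Me2).
- Enabling feature: in the carbocycle the secondary bromide C14 sits next to the quaternary gem-dimethyl carbon C15. This is the retron of a bromiranium ion opened at its tertiary end, and C10/C11 lie one six-membered ring away. The axial C15 methyl, 1,3 to C11, later steers the methyl addition.
- 20 ⇒ ketone 19 (C11-CH3, organocerium) ⇒ open-chain silyl enol ether 17 (C10-C15 bond by bromiranium ring closure). C11 is held one oxidation level higher, and Et3Si and CF3CO2 are temporary activators.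
- 17 ⇒ enone 13 (epoxidation, bromide opening, acylation, 1,4-hydrosilylation) ⇒ aldehyde 8 + ketophosphonate 12 (C9=C10, Horner–Wadsworth–Emmons).
- 8 ⇒ oxane 5 ⇒ bromochloride 3 ⇒ (S)-linalool 1. Ring order: oxane first (step 3), carbocycle last (step 13).

Key step: step 13

Assumption: (S)-(+)-linalool (coriandrol) is taken as a purchasable chiral-pool terpene; any residual (R)-enantiomer would be shed as diastereomers after the catalyst-controlled step 2.

## Route

Step 1
Reactants: 1 (S)-(+)-linalool
Product: 2 (2E,6S)-2,6-dimethylocta-2,7-diene-1,6-diol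
Conditions: SeO2 (cat.), t-BuOOH, salicylic acid (cat.), CH2Cl2, 0 °C to rt
Reagents that add atoms: tert-butyl hydroperoxide, CC(C)(C)OO
Why: Riley allylic oxidation (ene reaction, then [2,3]-sigmatropic shift) should hydroxylate only the methyl group trans to the chain on the one trisubstituted olefin, giving the (E)-allylic alcohol (C8-OH) and leaving C3 untouched.

Step 2
Reactants: 2 (2E,6S)-2,6-dimethylocta-2,7-diene-1,6-diol
Product: 3 (2S,3R,6S)-3-bromo-2-chloro-2,6-dimethyloct-7-ene-1,6-diol
Conditions: NBS, ClTi(OiPr)3, 2,4-di-tert-butyl-6-{[(1-hydroxy-3,3-dimethyl-1,1-diphenylbutan-2-yl)imino]methyl}phenol (cat., the antipode that gives 6R,7S), hexanes–CH2Cl2, −20 °C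
Reagents that add atoms: N-bromosuccinimide, O=C1CCC(=O)N1Br; chlorotitanium triisopropoxide, CC(C)O[Ti](Cl)(OC(C)C)OC(C)C
Why: In this titanium-catalysed enantioselective bromochlorination of an allylic alcohol the C8 alkoxide binds to the chiral titanium Schiff-base complex, Br+ reaches one face of C6=C7 and chloride opens the bromiranium ion anti at the tertiary carbon C7, so catalyst control sets 6R and 7S independently of C3 while the far less nucleophilic vinyl group stays out.

Step 3
Reactants: 3 (2S,3R,6S)-3-bromo-2-chloro-2,6-dimethyloct-7-ene-1,6-diol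
Product: 5 [(2S,3R,6S)-3-bromo-6-ethenyl-2,6-dimethyloxan-2-yl]methanol, via bromiranium ion 4 (not isolated)
Conditions: (CF3)2CHOH, NaHCO3 (solid), 40 °C
Reagents that add atoms: none
Why: In this solvolysis of a vicinal bromochloride as a bromiranium surrogate, ionisation of the tertiary C7-Cl bond is assisted by the anti C6 bromine and the C3 hydroxyl opens ion 4 at C7 from the side that chloride left (double inversion, net retention at C7, C6 untouched), a 6-endo closure to which any 5-exo product should return because its tertiary bromide re-ionises under the same conditions.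

Step 4
Reactants: 5 [(2S,3R,6S)-3-bromo-6-ethenyl-2,6-dimethyloxan-2-yl]methanol
Product: 6 (2S,3R,6S)-3-bromo-6-ethenyl-2,6-dimethyloxane-2-carbaldehyde
Conditions: 2,2,6,6-tetramethylpiperidine-1-oxyl (cat.), PhI(OAc)2, CH2Cl2, rt
Reagents that add atoms: none
Why: Oxoammonium-mediated oxidation of the primary alcohol should stop at the aldehyde, which has no α-hydrogen and so can neither epimerise nor eliminate.

Step 5
Reactants: 6 (2S,3R,6S)-3-bromo-6-ethenyl-2,6-dimethyloxane-2-carbaldehyde
Product: 7 (2S,3R,6S)-3-bromo-6-ethenyl-2-(2-methoxyethenyl)-2,6-dimethyloxane (E/Z mixture, E isomer drawn)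
Conditions: Ph3P(CH2OMe)Cl, KN(SiMe3)2, THF, −78 to 0 °C
Reagents that add atoms: (methoxymethyl)triphenylphosphonium chloride, COC[P+](c1ccccc1)(c1ccccc1)c1ccccc1.[Cl-]
Why: Wittig olefination with the non-stabilised methoxymethylidene ylide adds the missing carbon C9 to the hindered, non-enolisable aldehyde, and the geometry of the enol ether is of no consequence.

Step 6
Reactants: 7 (2S,3R,6S)-3-bromo-6-ethenyl-2-(2-methoxyethenyl)-2,6-dimethyloxane
Product: 8 [(2S,3R,6S)-3-bromo-6-ethenyl-2,6-dimethyloxan-2-yl]acetaldehyde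
Conditions: p-TsOH·H2O (cat.), acetone–H2O, rt
Reagents that add atoms: water, O
Why: Mild acid-catalysed enol ether hydrolysis should free the aldehyde without ionising the oxane C3-O bond, and no stereocentre is touched.

Step 7
Reactants: 9 dimethyl (2-oxopropyl)phosphonate; 10 prenyl bromide (1-bromo-3-methylbut-2-ene)
Product: 12 dimethyl (6-methyl-2-oxohept-5-en-1-yl)phosphonate, via phosphonate dianion 11 (not isolated)
Conditions: NaH, THF, 0 °C; n-BuLi, 0 °C; 10, 0 °C to rt; then H2O
Reagents that add atoms: none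
Why: In this γ-alkylation of a β-ketophosphonate dianion the more basic terminal carbanion of 11 should be prenylated in SN2 fashion, giving C10 to C15 in one step.

Step 8
Reactants: 8 [(2S,3R,6S)-3-bromo-6-ethenyl-2,6-dimethyloxan-2-yl]acetaldehyde; 12 dimethyl (6-methyl-2-oxohept-5-en-1-yl)phosphonate
Product: 13 (2E)-1-[(2S,3R,6S)-3-bromo-6-ethenyl-2,6-dimethyloxan-2-yl]-8-methylnona-2,7-dien-4-one
Conditions: LiCl, i-Pr2NEt, MeCN, rt
Reagents that add atoms: none
Why: Horner–Wadsworth–Emmons olefination under LiCl/amine conditions is mild enough for the β-alkoxy aldehyde and the secondary bromide and should give the (E)-enone.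

Step 9
Reactants: 13 (2E)-1-[(2S,3R,6S)-3-bromo-6-ethenyl-2,6-dimethyloxan-2-yl]-8-methylnona-2,7-dien-4-one
Product: 14 (2E)-1-[(2S,3R,6S)-3-bromo-6-ethenyl-2,6-dimethyloxan-2-yl]-6-[(2S)-3,3-dimethyloxiran-2-yl]hex-2-en-4-one
Conditions: 1,2:4,5-di-O-isopropylidene-β-L-erythro-2,3-hexodiulo-2,6-pyranose (cat.), KHSO5, K2CO3, Bu4NHSO4 (cat.), MeCN–CH2(OMe)2–aq. borate buffer, 0 °C
Reagents that add atoms: potassium peroxymonosulfate, [K+].[O-]S(=O)(=O)OO
Why: In this Shi epoxidation the chiral dioxirane should attack only the electron-rich trisubstituted C14=C15 olefin (enone and vinyl group are too electron-poor), and the L-fructose-derived ketone sets 14S through the spiro transition state under catalyst control.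

Step 10
Reactants: 14 (2E)-1-[(2S,3R,6S)-3-bromo-6-ethenyl-2,6-dimethyloxan-2-yl]-6-[(2S)-3,3-dimethyloxiran-2-yl]hex-2-en-4-one
Product: 15 (2E,7R)-7-bromo-1-[(2S,3R,6S)-3-bromo-6-ethenyl-2,6-dimethyloxan-2-yl]-8-hydroxy-8-methylnon-2-en-4-one
Conditions: Li2NiBr4, THF, 0 °C; then H2O
Reagents that add atoms: dilithium tetrabromonickelate, [Li+].[Li+].[Ni+2].[Br-].[Br-].[Br-].[Br-]
Why: SN2 opening of the epoxide by the soft bromide of Li2NiBr4 at the less substituted carbon C14 should invert it to 14R and leave the tertiary C15 hydroxyl.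

Step 11
Reactants: 15 (2E,7R)-7-bromo-1-[(2S,3R,6S)-3-bromo-6-ethenyl-2,6-dimethyloxan-2-yl]-8-hydroxy-8-methylnon-2-en-4-one
Product: 16 (3R,7E)-3-bromo-9-[(2S,3R,6S)-3-bromo-6-ethenyl-2,6-dimethyloxan-2-yl]-2-methyl-6-oxonon-7-en-2-yl trifluoroacetate
Conditions: (CF3CO)2O, pyridine, CH2Cl2, 0 °C
Reagents that add atoms: trifluoroacetic anhydride, O=C(OC(=O)C(F)(F)F)C(F)(F)F
Why: Acylation with the very reactive anhydride turns the tertiary hydroxyl into a leaving group under conditions too weakly basic to close the bromohydrin back to the epoxide.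

Step 12
Reactants: 16 (3R,7E)-3-bromo-9-[(2S,3R,6S)-3-bromo-6-ethenyl-2,6-dimethyloxan-2-yl]-2-methyl-6-oxonon-7-en-2-yl trifluoroacetate
Product: 17 (3R,6Z)-3-bromo-9-[(2S,3R,6S)-3-bromo-6-ethenyl-2,6-dimethyloxan-2-yl]-2-methyl-6-(triethylsilyloxy)non-6-en-2-yl trifluoroacetate
Conditions: RhCl(PPh3)3 (cat.), Et3SiH, THF, 50 °C
Reagents that add atoms: triethylsilane, CC[SiH](CC)CC
Why: Rhodium-catalysed 1,4-hydrosilylation of the enone through its s-cis conformer should give the regiodefined (Z)-silyl enol ether C10=C11, which deprotonation of the saturated ketone could not deliver selectively.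

Step 13
Reactants: 17 (3R,6Z)-3-bromo-9-[(2S,3R,6S)-3-bromo-6-ethenyl-2,6-dimethyloxan-2-yl]-2-methyl-6-(triethylsilyloxy)non-6-en-2-yl trifluoroacetate
Product: 19 (2R,4R)-4-bromo-2-{2-[(2S,3R,6S)-3-bromo-6-ethenyl-2,6-dimethyloxan-2-yl]ethyl}-3,3-dimethylcyclohexan-1-one, via bromiranium ion 18 (not isolated)
Conditions: MeAlCl2, CH2Cl2 (high dilution), −78 °C; then H2O
Reagents that add atoms: none
Why: Proposed new method: MeAlCl2 pulls the tertiary trifluoroacetate off C15 while the anti-periplanar C14 bromine closes to bromiranium ion 18, whose tertiary carbon C15 is attacked by C10 of the (Z)-silyl enol ether, and loss of the silyl group from the silyloxocarbenium ion leaves the C11 ketone. The closest known reaction types are the Lewis-acid α-tert-alkylation of silyl enol ethers by tertiary halides or esters, the MeAlCl2-promoted cation–olefin cyclisation ended by a silyl enol ether, and the enantiospecific polyene cyclisation of bromiranium ions released from enantiopure bromohydrin esters or vicinal bromochlorides; new is only their combination, a bromiranium ion met by an enol ether. The carbocycle (C10, C11, C12, C13, C14, C15) closes 6-endo-trig at the enol ether and endo at the three-membered ring (both bromiranium carbons end up in the new ring) through a chair. C14 is carried over unchanged (14R from step 10) because bromine never leaves it and C15 is not stereogenic, while the new centre C10 is set by the chair, in which C14-Br is equatorial and the Z geometry places the C9 chain trans to C12 and thus equatorial, cis to bromine (10R), which should also be the more stable epimer of this enolisable centre. The step needs carbon attack at C15 rather than transfer of Br+ to the electron-rich enol ether, proton loss to an isopropenyl group or ionisation of the allylic C3-O bond; this should be secured by the six-membered chair, the cationic weight on tertiary C15, high dilution at low temperature, the proton-scavenging Al-CH3 bond and the shielding of the oxane oxygen by its two fully substituted neighbours C3 and C7.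

Step 14
Reactants: 19 (2R,4R)-4-bromo-2-{2-[(2S,3R,6S)-3-bromo-6-ethenyl-2,6-dimethyloxan-2-yl]ethyl}-3,3-dimethylcyclohexan-1-one
Product: 20 (1S,2R,4R)-4-bromo-2-{2-[(2S,3R,6S)-3-bromo-6-ethenyl-2,6-dimethyloxan-2-yl]ethyl}-1,3,3-trimethylcyclohexan-1-ol (target)
Conditions: CeCl3, MeLi, THF, −78 °C; then H2O
Reagents that add atoms: methyllithium, [Li]C
Why: In this organocerium 1,2-addition (non-basic, so no enolisation and no 1,3-elimination of bromide) the axial C15 methyl group blocks the axial approach to C11, so methyl should enter equatorially and give the axial 11S alcohol, cis to the C9 chain and on the same face as C14-Br, from which it cannot displace that bromide.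

## Compound list

1 | (S)-(+)-linalool, (3S)-3,7-dimethylocta-1,6-dien-3-ol | C=C[C@](O)(C)CCC=C(C)C | starting material
2 | (2E,6S)-2,6-dimethylocta-2,7-diene-1,6-diol | C=C[C@](O)(C)CC/C=C(\C)CO | intermediate
3 | (2S,3R,6S)-3-bromo-2-chloro-2,6-dimethyloct-7-ene-1,6-diol | C=C[C@](O)(C)CC[C@@H](Br)[C@](C)(CO)Cl | intermediate
4 | bromiranium ion from 3 (Br bridging C6 and C7), not isolated | C=C[C@](O)(C)CC[C@H]1[Br+][C@]1(C)CO | intermediate
5 | [(2S,3R,6S)-3-bromo-6-ethenyl-2,6-dimethyloxan-2-yl]methanol | C=C[C@]1(C)CC[C@@H](Br)[C@](C)(CO)O1 | intermediate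
6 | (2S,3R,6S)-3-bromo-6-ethenyl-2,6-dimethyloxane-2-carbaldehyde | C=C[C@]1(C)CC[C@@H](Br)[C@](C)(C=O)O1 | intermediate
7 | (2S,3R,6S)-3-bromo-6-ethenyl-2-(2-methoxyethenyl)-2,6-dimethyloxane (E/Z mixture, E drawn) | C=C[C@]1(C)CC[C@@H](Br)[C@](C)(/C=C/OC)O1 | intermediate
8 | [(2S,3R,6S)-3-bromo-6-ethenyl-2,6-dimethyloxan-2-yl]acetaldehyde | C=C[C@]1(C)CC[C@@H](Br)[C@](C)(CC=O)O1 | intermediate
9 | dimethyl (2-oxopropyl)phosphonate | COP(=O)(OC)CC(C)=O | starting material
10 | prenyl bromide, 1-bromo-3-methylbut-2-ene | CC(C)=CCBr | starting material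
11 | sodium lithium dianion of 9, not isolated | [Na+].[Li+].[CH2-]C(=O)[CH-]P(=O)(OC)OC | intermediate
12 | dimethyl (6-methyl-2-oxohept-5-en-1-yl)phosphonate | COP(=O)(OC)CC(=O)CCC=C(C)C | intermediate
13 | (2E)-1-[(2S,3R,6S)-3-bromo-6-ethenyl-2,6-dimethyloxan-2-yl]-8-methylnona-2,7-dien-4-one | C=C[C@]1(C)CC[C@@H](Br)[C@](C)(C/C=C/C(=O)CCC=C(C)C)O1 | intermediate
14 | (2E)-1-[(2S,3R,6S)-3-bromo-6-ethenyl-2,6-dimethyloxan-2-yl]-6-[(2S)-3,3-dimethyloxiran-2-yl]hex-2-en-4-one | C=C[C@]1(C)CC[C@@H](Br)[C@](C)(C/C=C/C(=O)CC[C@@H]2OC2(C)C)O1 | intermediate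
15 | (2E,7R)-7-bromo-1-[(2S,3R,6S)-3-bromo-6-ethenyl-2,6-dimethyloxan-2-yl]-8-hydroxy-8-methylnon-2-en-4-one | C=C[C@]1(C)CC[C@@H](Br)[C@](C)(C/C=C/C(=O)CC[C@@H](Br)C(C)(C)O)O1 | intermediate
16 | tertiary trifluoroacetate of 15 | C=C[C@]1(C)CC[C@@H](Br)[C@](C)(C/C=C/C(=O)CC[C@@H](Br)C(C)(C)OC(=O)C(F)(F)F)O1 | intermediate
17 | (Z)-triethylsilyl enol ether (C10=C11) bearing the C14 bromide and the C15 trifluoroacetate | C=C[C@]1(C)CC[C@@H](Br)[C@](C)(CC/C=C(\O[Si](CC)(CC)CC)CC[C@@H](Br)C(C)(C)OC(=O)C(F)(F)F)O1 | intermediate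
18 | bromiranium ion from 17 (Br bridging C14 and C15, aluminate counter-ion), not isolated | C=C[C@]1(C)CC[C@@H](Br)[C@](C)(CC/C=C(\O[Si](CC)(CC)CC)CC[C@H]2[Br+]C2(C)C)O1 | intermediate
19 | (2R,4R)-4-bromo-2-{2-[(2S,3R,6S)-3-bromo-6-ethenyl-2,6-dimethyloxan-2-yl]ethyl}-3,3-dimethylcyclohexan-1-one | C=C[C@]1(C)CC[C@@H](Br)[C@](C)(CC[C@@H]2C(C)(C)[C@H](Br)CCC2=O)O1 | intermediate
20 | (1S,2R,4R)-4-bromo-2-{2-[(2S,3R,6S)-3-bromo-6-ethenyl-2,6-dimethyloxan-2-yl]ethyl}-1,3,3-trimethylcyclohexan-1-ol | C=C[C@]1(C)CC[C@@H](Br)[C@](C)(CC[C@@H]2C(C)(C)[C@H](Br)CC[C@]2(C)O)O1 | target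

## Step count and risks

Total step count: 14. Longest linear sequence: 13 (steps 1 to 6 and 8 to 14).

**Risk 1, step 13 (bears the label).**
- What may go wrong: transfer of Br+ from the bromiranium ion to the very electron-rich enol ether, which would undo the bromide stereocentre, or loss of the silyl group before the ring closes.
- The fallback uses known chemistry, sets out from 14 and comes back at 19. It replaces the enol ether by an allylsilane, the classical regiodefining terminator of cation–olefin cyclisations, and recovers the ketone by oxidative cleavage.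
- Conjugate reduction of 14 with LiBH(s-Bu)3 at −78 °C, with trapping of the enolate by N-(5-chloropyridin-2-yl)bis(trifluoromethanesulfonimide), should give the (Z)-enol triflate F1.
- Kumada-type coupling with Me3SiCH2MgCl under Pd(PPh3)4 should give the allylsilane F2 with retention of geometry.
- Li2NiBr4 should open the epoxide to the bromohydrin F3, and (CF3CO)2O/pyridine should give the trifluoroacetate F4.
- MeAlCl2 at −78 °C should then close the same ring through the same chair, with loss of the silyl group, to the exocyclic methylene compound F5.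
- mCPBA should epoxidise only the 1,1-disubstituted olefin to the spiro-epoxide F6, and H5IO6 should cleave it to 19.

**Risk 2, step 10.**
- What may go wrong: loose, SN1-like attack of bromide at the tertiary carbon C15, participation of the C11 carbonyl oxygen, or Lewis-acid rearrangement of the epoxide.
- The fallback sets out from dianion 11 and aldehyde 8 and comes back at 19 (through 18). It makes the C14 bromide by the reaction type of step 2 instead of by epoxide opening.
- Prenol is bromochlorinated (NBS, ClTi(OiPr)3, the same Schiff-base ligand) to (2R)-2-bromo-3-chloro-3-methylbutan-1-ol F7.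
- (CF3SO2)2O/2,6-lutidine should give the triflate F8, and alkylation of 11 with F8 at −78 °C should give the ketophosphonate F9.
- Olefination of 8 under the conditions of step 8 should give the enone F10, and hydrosilylation as in step 12 the silyl enol ether F11.
- MeAlCl2 should abstract the tertiary chloride of F11 to give 18 and then 19.

**Risk 3, step 2.**
- What may go wrong: the free tertiary C3 hydroxyl competes for titanium, with erosion of facial selectivity, or intercepts the bromiranium ion before chloride does.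
- The fallback sets out from 2 and comes back at 5. It uses direct bromoetherification with Et2SBr·SbCl5Br in MeNO2 at low temperature, without catalyst control.
- Because C3 is fixed, the products of attack on the two olefin faces and the five-membered-ring isomers are diastereomers or constitutional isomers of 5 and would be removed by chromatography.
- This fallback makes no compound outside the list (F0).

## Further compounds

F1 | step 13 | (Z)-enol triflate (C10=C11) with intact (14S)-epoxide | C=C[C@]1(C)CC[C@@H](Br)[C@](C)(CC/C=C(\OS(=O)(=O)C(F)(F)F)CC[C@@H]2OC2(C)C)O1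
F2 | step 13 | (Z)-allylsilane, C11 bearing CH2SiMe3, with intact epoxide | C=C[C@]1(C)CC[C@@H](Br)[C@](C)(CC/C=C(\C[Si](C)(C)C)CC[C@@H]2OC2(C)C)O1
F3 | step 13 | (14R)-bromohydrin of the allylsilane | C=C[C@]1(C)CC[C@@H](Br)[C@](C)(CC/C=C(\C[Si](C)(C)C)CC[C@@H](Br)C(C)(C)O)O1
F4 | step 13 | tertiary trifluoroacetate of F3 | C=C[C@]1(C)CC[C@@H](Br)[C@](C)(CC/C=C(\C[Si](C)(C)C)CC[C@@H](Br)C(C)(C)OC(=O)C(F)(F)F)O1
F5 | step 13 | bromocyclohexane with exocyclic methylene at C11 | C=C[C@]1(C)CC[C@@H](Br)[C@](C)(CC[C@@H]2C(C)(C)[C@H](Br)CCC2=C)O1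
F6 | step 13 | spiro-epoxide at C11 (oxygen equatorial) | C=C[C@]1(C)CC[C@@H](Br)[C@](C)(CC[C@@H]2C(C)(C)[C@H](Br)CC[C@]23CO3)O1
F7 | step 10 | (2R)-2-bromo-3-chloro-3-methylbutan-1-ol | OC[C@@H](Br)C(C)(C)Cl
F8 | step 10 | (2R)-2-bromo-3-chloro-3-methylbutyl trifluoromethanesulfonate | O=S(=O)(OC[C@@H](Br)C(C)(C)Cl)C(F)(F)F
F9 | step 10 | dimethyl [(5R)-5-bromo-6-chloro-6-methyl-2-oxoheptyl]phosphonate | COP(=O)(OC)CC(=O)CC[C@@H](Br)C(C)(C)Cl
F10 | step 10 | (E)-enone bearing the (14R)-bromide and the C15 chloride | C=C[C@]1(C)CC[C@@H](Br)[C@](C)(C/C=C/C(=O)CC[C@@H](Br)C(C)(C)Cl)O1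
F11 | step 10 | (Z)-triethylsilyl enol ether bearing the (14R)-bromide and the C15 chloride | C=C[C@]1(C)CC[C@@H](Br)[C@](C)(CC/C=C(\O[Si](CC)(CC)CC)CC[C@@H](Br)C(C)(C)Cl)O1
F0 | step 2 | none | none
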